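All runs stem from a simulated flask with constants of no real substance, and the scatter is random.

Ring cannot stand above the fraction of the charge that has left the starting material.

- theta: starting material 0.10 M; protic impurity 0.20 M; run made earlier
- flask: starting material 0.10 M; protic impurity 0.100 M; time 2.0 h

theta run (percent of the starting material charged)

| time / min | ring / % | starting material / % |
|---|---|---|
| 6.00 | 39.2 | 7.2 |
| 12.0 | 32.6 | 1.3 |
| 20.0 | 25.9 | 0.5 |
| 25.0 | 25.3 | 0 |
| 30.0 | 25.8 | 0.4 |
| 40.0 | 24.7 | 0 |

(standard deviation of a reading: 1 percentage point)

- the best time, 2.0 h at the latest, for ring
- the amount of ring, in percent of the starting material charged, at that time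

- no earlier run changes the charge of protic impurity; that part of a forecast is a guess

At 6.00 min the theta run has spent 93 percentage points of its starting material, and I guess that the flask peaks near that time and has spent as much. That is my first ceiling. Theta's ring reading there gives the ring share, ring still standing per unit of starting material spent, 0.422. The rest of what was spent is unaccounted for.

If the impurity takes none of that rest, the flask keeps this share, and my floor is 39.2 %. If it takes the whole rest, then half the impurity halves the ratio of rest to ring. The share becomes 0.594, and my tightened ceiling is 55.1 %.

The forecast says 52 % at 0.12 h, within 40 % to 68 %, arguing: “Halving the impurity should slow ring loss and cut diversion”. Its value lies inside my bracket, below the ceiling and above the floor.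

The flask gives 44.2 % at 0.0968 h, with 9.53 % starting material left.

    starting material + protic impurity → quenched substrate (k = 0.0176 M⁻¹ s⁻¹)
    ring ⇌ isomer of the product (K = 1.60, k = 0.00217 s⁻¹)
    2 starting material ⇌ open dimer (K = 10.0 M⁻¹, k = 0.134 M⁻¹ s⁻¹)
    starting material → ring (k = 0.00752 s⁻¹)
    starting material + ring → side product (k = 0.0110 M⁻¹ s⁻¹)

The flask's ring share is therefore 0.488, above theta's and below my ceiling share. At 0.0345 h ring is made 2.64 times faster than it is used up. Its forward half-life to the isomer of the product, 0.089 h, is far shorter than the 2.0 h allowed, and ring ends at 29.3 %. The neighbour with 0.025 M starting material has the same impurity charge, so the flask's share and the same spent fraction give 45.4 %. The computed neighbour reaches 49.8 %, more than that.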